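Compounds are numbered 1–17 in the order of the steps; the same numbers are used in every section. Flavone numbering (O1, C2 … C8a) is used for 15–17, pyranone numbering (O1, C2 aryl, C3 OMe, C4 carbonyl, C5, C6) for 5 and 6, and cyclobutenone numbering (C1 carbonyl, C2, C3, C4 carbinol carbon) for 9–12.

## Analysis of the target

The target 17 is a flavone: a 4H-chromen-4-one in which the benzo ring A is fused to the 4-pyranone ring C, with a 4-methoxyphenyl group (ring B) on C2. It has no stereocentre and no other element of chirality, so the problem is one of constitution only. Ring A is fully substituted: C5, C6, C7 and C8 carry OMe, OMe, OH and OMe, and the two remaining carbons are the fusion atoms C4a and C8a. C3 carries a further methoxy group. The difficulty is to place four contiguous oxygens on ring A with exactly one of them, O7, free while both its neighbours are methylated. Late oxidation of a simpler flavone cannot be steered to these positions, and demethylation of a permethyl ether would attack the chelated C5 ether before the C7 one. The sensitive groups are the 4-pyranone (a vinylogous ester open to conjugate attack and ring opening), the C5 methoxy group peri to the carbonyl (labile to Lewis acids) and the free 7-hydroxyl, a vinylogous acid. The strategy rests on the fact that C5–C8 are four contiguous oxygen-bearing carbons, the pattern of a squaric diester, while C4a and C8a correspond to the C5=C6 bond of a monocyclic 2-aryl-3-methoxy-4-pyranone. Ring A can therefore be grown onto a finished ring C.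

## Retrosynthetic reasoning

**17 back to 15.** The last operations are kept trivial. The O7–H of 17 is traced to a tert-butyl ether in 16, and the O8–CH3 bond of 16 is cut to give phenol 15. A tert-butyl ether is chosen because a Brønsted acid removes it without touching any methyl ether, including the Lewis-acid-sensitive one at C5. What is gained is that O7 and O8 are already different in 15, so no selective methylation or demethylation is needed on the flavone.

**15 back to 12 (the strategic cut).** The C8–C8a bond of ring A is cut, and ring A unfolds through dienone 14 and dienylketene 13 to the cyclobutenone 12. This cut is preferred to any ring C disconnection because it turns the hexasubstituted benzene into a four-membered ring that already carries all four oxygens. C1 of 12 (the carbonyl) becomes C8 with its free hydroxyl, C2 becomes C7, C3 becomes C6 and C4 becomes C5. Forward, the reaction has to open the cyclobutenone with the pyranonyl group turned toward the ketene and close the new ring on the CH carbon of the pyranone. The oxygen on C2 must be the tert-butyl ether and the one on C3 a methyl ether, and that assignment must be beyond doubt.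

**12 back to 10.** The C3 oxygen–methyl bond of 12 is cut and C3 is traced to a tert-butoxy group in 10, through the vinylogous acid 11. A diester with two different alkyl groups would give 12 more directly, but only if the organometallic reagent told apart two carbonyl groups that differ by a remote alkyl group. That selectivity cannot be predicted. In 10 the C3 tert-butoxy group is a vinylogous tert-butyl ester and the C2 one is an enol ether, so acid should remove only the former. In 11 the carbons C1 and C3 are equivalent by tautomerism, because both are bonded to C2 and to C4. Methylation at either oxygen therefore gives the same compound 12, and the regiochemical question disappears by symmetry.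

**10 back to 6 and 7.** The methyl ether on the carbinol oxygen of 10 is cut to give 9. Then the bond between C4 of the cyclobutenone and C5 of the pyranone is cut, giving the 5-iodopyranone 6 as the source of a C5 nucleophile and the symmetrical squaric ester 7 as the electrophile. Because the two carbonyl groups of 7 are equivalent, the addition has no regiochemistry to control. Forward, the metalated pyranone must be generated cold enough that it neither opens by β-elimination of the ring oxygen nor is attacked by the exchange reagent.

**6 back to 5.** The C5–I bond is cut. C5 is the α-carbon of the vinylogous ester and the only unsubstituted nucleophilic position of 5, so electrophilic iodination should find it.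

**5 back to 2 and 3.** Ring C is opened at O1–C6, and the C5=C6 bond is cut, through enaminone 4. C6 comes from the amide acetal 3, and the remaining five ring atoms from the 1,3-diketone 2. The acetal can condense only at the methyl group of 2, because the carbon between the carbonyls has a single hydrogen.

**2 back to 1.** The bond between the methoxy-bearing carbon and the acetyl carbonyl is cut, leading to the α-methoxy ketone 1 and an acetyl donor. Ketone 1 already contains ring B, C2 and C3 with their oxygens.

## Alternatives that were turned down

**Alternative 1:** Ring A would be bought as a finished piece, the iodoarene A2, and the C4 carbon would come from carbon monoxide A3. The cuts are C4a–C4 and C3–C4. Forward, A2, A3 and ketone 1 would be joined by a zerovalent palladium catalyst (oxidative addition, insertion of A3, acylation of the ketone enolate) to the open 1,3-diketone A1. Acid would then remove both methoxymethyl groups and close O1–C2 by cyclodehydration, so 17 would follow from A1 in one operation.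
- For it: it is convergent, uses 1 as it stands, and distinguishes O7 from the outset. Its end game is shorter than the one chosen here, and on that point it is the stronger plan.
- Against it: A2 is a hexasubstituted benzene carrying the very oxygen pattern that makes the target hard. It would have to be assembled over many steps of oxidation and protection, each with its own regiochemical question. The aroylpalladium intermediate has two ortho substituents and the enolate of 1 is branched by its methoxy group, so the acyl transfer is the slow step of the cycle. The 2-substituted diketone A1 is also open to retro-Claisen cleavage under the basic coupling conditions.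
- Comparison: the chosen route accepts a less certain key step but draws all four ring A oxygens from one four-carbon reagent. This alternative only moves the difficulty into the preparation of A2.

**Alternative 2:** Rings A and B would be joined through ring C by cutting C8a–O1 and C4a–C4 (aryne insertion) and O1–C2 (ring closure). Fluoride would release the aryne from the silyl triflate A5. The carboxylate of acid A6 would add through oxygen at the aryne carbon remote from the methoxy group, the aryl anion next to that methoxy group would attack the carboxyl carbon, and the ortho-hydroxyaryl ynone A7 would close to flavone A4.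
- For it: three bonds and ring C form in one flask under mild conditions, and the polarisation of a 3-alkoxyaryne directs the addition in the sense needed. On the reliability of the bond-forming event it is at least the equal of the chosen plan.
- Against it: A4 lacks the oxygens at C3 and C8. C8 would have to be brominated and methoxylated under copper catalysis, C3 hydroxylated and methylated, and the benzyl ether removed, about five steps after the key step. A5 needs its own silylation sequence from a trioxygenated phenol. The phenoxide of A7 can also close in the 5-exo sense to an aurone.
- Comparison: this alternative pays for two of the oxygens one at a time. The squarate route installs C5–C8 with their oxygens in a single ring-forming step and needs no oxidation of the flavone.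

**Alternative 3:** The cuts are C3–C4 and C8a–O1, with ring A supplied as the 2-bromobenzoyl chloride A9. The lithium enolate of 1 would be C-acylated by A9, and the enolate oxygen of the resulting diketone would displace bromide under copper catalysis in the same flask, closing ring C to give A8. Hydrogenolysis of the benzyl ether would finish the synthesis.
- For it: every bond-forming event is a well-understood ionic or copper-mediated process, all oxygens are in place before the rings are joined, and the end game is one neutral step. In predictability it is the strongest of the plans, stronger than the one chosen.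
- Against it: A9 is again a fully substituted benzene (acid chloride, bromide, three methyl ethers and one benzyl ether in a fixed order). Its linear preparation from a gallic-acid-type precursor needs an extra ring oxidation, a selective dealkylation and a regioselective bromination, and would outweigh the rest of the route. Acylation of a lithium enolate by a doubly ortho-substituted aroyl chloride is slow and competes with O-acylation.
- Comparison: the chosen strategy gives up some predictability but replaces the long arene synthesis with one ring-forming step in which the distinction of O7 arises from the mechanism.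

Key step: step 7

Remark: di-tert-butyl squarate 7 is taken to be a catalogue compound; compounds 9–12 and 14 are racemic, and their single stereocentre disappears in step 7.

## Route

Step 1
Reactants: 1 2-methoxy-1-(4-methoxyphenyl)ethanone
Product: 2 2-methoxy-1-(4-methoxyphenyl)butane-1,3-dione
Conditions: 1-acetylbenzotriazole (1.1 equiv), MgBr2·OEt2 (2.5 equiv), i-Pr2NEt (3 equiv), CH2Cl2, rt
Reagents that add atoms: 1-acetyl-1H-benzotriazole, CC(=O)n1nnc2ccccc21
Why: Soft enolisation followed by crossed Claisen-type C-acylation: MgBr2 chelated between the carbonyl and the α-methoxy oxygen makes the α-CH2 acidic enough for the amine base, and the magnesium enolate is acylated at carbon by the N-acylbenzotriazole. The product stays as its magnesium diketonate, which should prevent a second acylation.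

Step 2
Reactants: 2 2-methoxy-1-(4-methoxyphenyl)butane-1,3-dione; 3 N,N-dimethylformamide dimethyl acetal
Product: 5 3-methoxy-2-(4-methoxyphenyl)-4H-pyran-4-one, via enaminone 4 (not isolated)
Conditions: Me2NCH(OMe)2 (2 equiv), PhMe, 90 °C; evaporate; then TFA, CH2Cl2, rt
Reagents that add atoms: none
Why: The carbon between the carbonyls has one hydrogen and cannot form an aminomethylene group, so the amide acetal condenses at the methyl ketone to give 4. Under acid the enol oxygen of the aryl ketone adds to the enaminone β-carbon and dimethylamine is expelled (6-endo addition–elimination), the standard 4-pyranone synthesis from 1,3-diketones.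

Step 3
Reactants: 5 3-methoxy-2-(4-methoxyphenyl)-4H-pyran-4-one
Product: 6 5-iodo-3-methoxy-2-(4-methoxyphenyl)-4H-pyran-4-one
Conditions: NIS (1.1 equiv), TFA (0.2 equiv), MeCN, rt, dark
Reagents that add atoms: N-iodosuccinimide, O=C1CCC(=O)N1I
Why: Electrophilic iodination of a vinylogous ester at its α-carbon: C5 is the only unsubstituted nucleophilic carbon of the pyranone, C6 being its electrophilic β-position. The anisyl ring is deactivated by conjugation with the pyranone and is blocked para to its methoxy group.

Step 4
Reactants: 6 5-iodo-3-methoxy-2-(4-methoxyphenyl)-4H-pyran-4-one; 7 di-tert-butyl squarate (3,4-di-tert-butoxycyclobut-3-ene-1,2-dione)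
Product: 9 2,3-di-tert-butoxy-4-hydroxy-4-[5-methoxy-6-(4-methoxyphenyl)-4-oxo-4H-pyran-3-yl]cyclobut-2-en-1-one (racemic), via pyranonylmagnesium chloride 8 (not isolated)
Conditions: i-PrMgCl·LiCl (1.05 equiv), THF, –40 °C, 30 min; cannulate into 7 (1.2 equiv), THF, –78 → –20 °C; aq. NH4Cl
Reagents that add atoms: none
Why: Iodine–magnesium exchange with the turbo Grignard reagent is fast at low temperature on α-iodo-β-alkoxy enones (3-iodochromones and 5-iodo-1,3-dioxin-4-ones behave this way) and gives a Grignard reagent chelated to the C4 carbonyl. It adds 1,2 to one of the two equivalent carbonyl groups of 7, so no regiochemical question arises; the carbinol stereocentre forms as the racemate and is destroyed in step 7.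

Step 5
Reactants: 9 2,3-di-tert-butoxy-4-hydroxy-4-[5-methoxy-6-(4-methoxyphenyl)-4-oxo-4H-pyran-3-yl]cyclobut-2-en-1-one (racemic)
Product: 10 2,3-di-tert-butoxy-4-methoxy-4-[5-methoxy-6-(4-methoxyphenyl)-4-oxo-4H-pyran-3-yl]cyclobut-2-en-1-one (racemic)
Conditions: MeI (10 equiv), Ag2O (3 equiv), 4 Å MS, MeCN, rt, dark
Reagents that add atoms: iodomethane, CI
Why: Purdie-type methylation with Ag2O and MeI is close to neutral and avoids the alkoxide-induced ring opening of 4-hydroxycyclobutenones. Methyl triflate is avoided because it would O-alkylate the pyranone carbonyl to a pyrylium salt.

Step 6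
Reactants: 10 2,3-di-tert-butoxy-4-methoxy-4-[5-methoxy-6-(4-methoxyphenyl)-4-oxo-4H-pyran-3-yl]cyclobut-2-en-1-one (racemic)
Product: 12 2-tert-butoxy-3,4-dimethoxy-4-[5-methoxy-6-(4-methoxyphenyl)-4-oxo-4H-pyran-3-yl]cyclobut-2-en-1-one (racemic), via 3-hydroxycyclobutenone 11 (not isolated)
Conditions: TFA (5 equiv), CH2Cl2, 0 °C; evaporate with PhMe below 20 °C; then TMSCHN2 (2 equiv), PhMe–MeOH (4:1), 0 °C; AcOH quench
Reagents that add atoms: trimethylsilyldiazomethane, C[Si](C)(C)C=[N+]=[N-]
Why: Protonation of the cyclobutenone carbonyl puts the positive charge on C3, whose tert-butoxy group then leaves as the tert-butyl cation as in the acidolysis of a tert-butyl ester; the C2 tert-butoxy group is an enol ether off the cationic carbon, and the protonated pyranone discourages ionisation at C4. In the vinylogous acid 11 the carbons C1 and C3 are interchangeable by tautomerism, so O-methylation by the diazoalkane (esterification of an acid) gives only racemic 12 whichever oxygen reacts.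

Step 7
Reactants: 12 2-tert-butoxy-3,4-dimethoxy-4-[5-methoxy-6-(4-methoxyphenyl)-4-oxo-4H-pyran-3-yl]cyclobut-2-en-1-one (racemic)
Product: 15 7-tert-butoxy-8-hydroxy-3,5,6-trimethoxy-2-(4-methoxyphenyl)-4H-chromen-4-one, via (Z)-dienylketene 13 (not isolated), via cyclohexadienone tautomer 14 (not isolated)
Conditions: degassed PhMe (0.02 M), 110 °C, Ar; p-xylene, 138 °C if ring opening is slow
Reagents that add atoms: none
Why: On heating, the C1–C4 bond of 12 opens in a conrotatory 4π electrocyclic reaction, and the C4 methoxy group, being the donor, rotates outward, so that in the (Z)-dienylketene 13 the pyranonyl group lies on the side of the ketene. The ketene C=C bond, the C3=C4 bond and the C5=C6 bond of the pyranone (numbering of 5) form a hexatriene that closes by a thermal disrotatory 6π electrocyclisation between the ketene carbon and the pyranone CH carbon, which makes the C8–C8a bond and the six-membered ring A in dienone 14. The only hydrogen of that ring sits on C8a, α to the new C8 ketone and on an oxygen-bearing carbon, and a proton shift gives phenol 15; aromatisation of ring A makes the sequence irreversible. The closest known reaction is the Moore rearrangement of squarate-derived 4-aryl- and 4-heteroaryl-4-alkoxycyclobutenones to hydroquinone monoethers, of which the pyranonyl case is a new member. No stereocentre is formed, since the carbinol centre of 12 and C8a of 14 both end as sp2 carbons. Three selectivities are needed: outward rotation of the methoxy group, secured by the donor at C4; closure at the CH carbon and not toward the pyranone carbonyl, secured because only the CH neighbour completes a conjugated triene; and placement of the oxygens, fixed by the atom mapping in which the ketene carbon becomes C8 with its free hydroxyl, C2 with its tert-butoxy group becomes C7, C3 becomes C6 and C4 becomes C5. Dilution and exclusion of air and moisture should keep the ketene from dimerising or being trapped.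

Step 8
Reactants: 15 7-tert-butoxy-8-hydroxy-3,5,6-trimethoxy-2-(4-methoxyphenyl)-4H-chromen-4-one
Product: 16 7-tert-butoxy-3,5,6,8-tetramethoxy-2-(4-methoxyphenyl)-4H-chromen-4-one
Conditions: MeI, K2CO3, acetone, reflux
Reagents that add atoms: iodomethane, CI
Why: Williamson etherification of the only free phenol; the tert-butyl ether and the chromone are inert to K2CO3 in acetone.

Step 9
Reactants: 16 7-tert-butoxy-3,5,6,8-tetramethoxy-2-(4-methoxyphenyl)-4H-chromen-4-one
Product: 17 7-hydroxy-3,5,6,8-tetramethoxy-2-(4-methoxyphenyl)-4H-chromen-4-one
Conditions: TFA–CH2Cl2 (1:4), 0 °C → rt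
Reagents that add atoms: none
Why: Acidolysis of the aryl tert-butyl ether by an E1 path releases the 7-hydroxyl as isobutene leaves. A Brønsted acid without a nucleophilic counter-ion does not touch the methyl ethers, including the C5 ether that a Lewis acid would cleave.

## Compound list

1 | 2-methoxy-1-(4-methoxyphenyl)ethanone | COCC(=O)c1ccc(OC)cc1 | starting material
2 | 2-methoxy-1-(4-methoxyphenyl)butane-1,3-dione | COc1ccc(cc1)C(=O)C(OC)C(C)=O | intermediate
3 | N,N-dimethylformamide dimethyl acetal | COC(OC)N(C)C | starting material
4 | (E)-5-(dimethylamino)-2-methoxy-1-(4-methoxyphenyl)pent-4-ene-1,3-dione | COc1ccc(cc1)C(=O)C(OC)C(=O)/C=C/N(C)C | intermediate (not isolated)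
5 | 3-methoxy-2-(4-methoxyphenyl)-4H-pyran-4-one | COc1ccc(-c2occc(=O)c2OC)cc1 | intermediate
6 | 5-iodo-3-methoxy-2-(4-methoxyphenyl)-4H-pyran-4-one | COc1ccc(-c2occ(I)c(=O)c2OC)cc1 | intermediate
7 | di-tert-butyl squarate (3,4-di-tert-butoxycyclobut-3-ene-1,2-dione) | CC(C)(C)OC1=C(OC(C)(C)C)C(=O)C1=O | starting material
8 | [5-methoxy-6-(4-methoxyphenyl)-4-oxo-4H-pyran-3-yl]magnesium chloride (LiCl complex) | COc1ccc(-c2occ([Mg]Cl)c(=O)c2OC)cc1 | intermediate (not isolated)
9 | 2,3-di-tert-butoxy-4-hydroxy-4-[5-methoxy-6-(4-methoxyphenyl)-4-oxo-4H-pyran-3-yl]cyclobut-2-en-1-one (racemic) | O=C1C(OC(C)(C)C)=C(OC(C)(C)C)C1(O)c1coc(-c2ccc(OC)cc2)c(OC)c1=O | intermediate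
10 | 2,3-di-tert-butoxy-4-methoxy-4-[5-methoxy-6-(4-methoxyphenyl)-4-oxo-4H-pyran-3-yl]cyclobut-2-en-1-one (racemic) | O=C1C(OC(C)(C)C)=C(OC(C)(C)C)C1(OC)c1coc(-c2ccc(OC)cc2)c(OC)c1=O | intermediate
11 | 2-tert-butoxy-3-hydroxy-4-methoxy-4-[5-methoxy-6-(4-methoxyphenyl)-4-oxo-4H-pyran-3-yl]cyclobut-2-en-1-one (racemic) | O=C1C(OC(C)(C)C)=C(O)C1(OC)c1coc(-c2ccc(OC)cc2)c(OC)c1=O | intermediate (not isolated)
12 | 2-tert-butoxy-3,4-dimethoxy-4-[5-methoxy-6-(4-methoxyphenyl)-4-oxo-4H-pyran-3-yl]cyclobut-2-en-1-one (racemic) | O=C1C(OC(C)(C)C)=C(OC)C1(OC)c1coc(-c2ccc(OC)cc2)c(OC)c1=O | intermediate
13 | (3Z)-2-tert-butoxy-3,4-dimethoxy-4-[5-methoxy-6-(4-methoxyphenyl)-4-oxo-4H-pyran-3-yl]buta-1,3-dien-1-one | O=C=C(OC(C)(C)C)/C(OC)=C(/OC)c1coc(-c2ccc(OC)cc2)c(OC)c1=O | intermediate (not isolated)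
14 | 7-tert-butoxy-3,5,6-trimethoxy-2-(4-methoxyphenyl)-4H-chromene-4,8(8aH)-dione (racemic) | COc1ccc(cc1)C1=C(OC)C(=O)C2=C(OC)C(OC)=C(OC(C)(C)C)C(=O)C2O1 | intermediate (not isolated)
15 | 7-tert-butoxy-8-hydroxy-3,5,6-trimethoxy-2-(4-methoxyphenyl)-4H-chromen-4-one | COc1ccc(-c2oc3c(O)c(OC(C)(C)C)c(OC)c(OC)c3c(=O)c2OC)cc1 | intermediate
16 | 7-tert-butoxy-3,5,6,8-tetramethoxy-2-(4-methoxyphenyl)-4H-chromen-4-one | COc1ccc(-c2oc3c(OC)c(OC(C)(C)C)c(OC)c(OC)c3c(=O)c2OC)cc1 | intermediate
17 | 7-hydroxy-3,5,6,8-tetramethoxy-2-(4-methoxyphenyl)-4H-chromen-4-one | COc1ccc(-c2oc3c(OC)c(O)c(OC)c(OC)c3c(=O)c2OC)cc1 | target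

## Step count and least certain steps

Total step count: 9. Longest linear sequence: 9 steps (1 to 17); 3 and 7 enter as purchased reagents.

**Step 7 (key step).** The ring closure has to take place at C6 of the pyranone, which is the electron-poor end of a push–pull double bond. Closure may therefore be slower than on an ordinary arene, leaving time for diversion of the ketene by dimerisation or adventitious nucleophiles. At the temperature of the thermal reaction the tert-butyl ether next to the newly formed phenol may also be lost by elimination of isobutene. The fallback sets out from 12 and returns at 15. It generates the ketene by light instead of heat: irradiation at about 365 nm in a flow reactor (PhMe or MeCN, 20 °C). Photochemical electrocyclic opening of cyclobutenones to vinylketenes is established. The isomer with the methoxy group turned inward can only revert to 12 and is recycled by the light, while isomer 13 closes as before. The thermal elimination channel is absent at ambient temperature.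

**Step 6.** The two tert-butyl groups may not be told apart well enough, so that both are lost. Alternatively the C4–OMe bond may ionise with the help of the C2 enol ether, and the second tert-butyl group would then be lost from the resulting cation to give a cyclobutenedione. The fallback sets out from 6 and returns at 12. It gives up the differentiation after the addition and uses a squarate that is already unsymmetrical:
- Dimethyl squarate F1 is hydrolysed once with NaOH (1 equiv, aqueous MeOH, 0 °C) to sodium 2-methoxy-3,4-dioxocyclobut-1-en-1-olate F2.
- AgNO3 precipitates silver 2-methoxy-3,4-dioxocyclobut-1-en-1-olate F3.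
- tert-Butyl chloride in Et2O alkylates F3 at oxygen to give tert-butyl methyl squarate F4, in the way the di-tert-butyl ester is classically made from the disilver salt.
- Grignard reagent 8, made from 6 as in step 4, is added to F4 at –78 °C. The carbinol 2-tert-butoxy-4-hydroxy-3-methoxy-4-[5-methoxy-6-(4-methoxyphenyl)-4-oxo-4H-pyran-3-yl]cyclobut-2-en-1-one F5 results from attack at the carbonyl next to the methoxy-bearing carbon. It is expected to predominate because the tert-butoxy group hinders its neighbouring carbonyl.
- F5 is separated by chromatography from its regioisomer 3-tert-butoxy-4-hydroxy-2-methoxy-4-[5-methoxy-6-(4-methoxyphenyl)-4-oxo-4H-pyran-3-yl]cyclobut-2-en-1-one F6.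
- Methylation of F5 with MeI and Ag2O as in step 5 gives 12.

**Step 4.** The magnesiated pyranone 8 may fragment by β-elimination of the ring oxygen (opening to an ynone enolate), or the exchange reagent may add in conjugate fashion at C6 before the exchange is complete. The fallback sets out from 6 and returns at 9. It changes both the metal and the way the nucleophile is made. Zinc dust with LiCl in THF at 25 °C inserts into the C–I bond to give [5-methoxy-6-(4-methoxyphenyl)-4-oxo-4H-pyran-3-yl]zinc iodide F7, which is not basic enough to fragment. Its addition to the strongly electrophilic carbonyl of 7 is then promoted by MgCl2, as in the known additions of arylzinc reagents to ketones.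

**Step 3.** Iodination may be slow at C5 of the weakly nucleophilic pyranone, and iodination ortho to the methoxy group of ring B may compete. The fallback sets out from 4, isolated after the first stage of step 2, and returns at 6. The halogen is introduced before the ring exists: I2 in CHCl3 at rt iodinates the enaminone α-carbon, by far the most nucleophilic site, and the resulting iminium ion is closed by the aryl ketone oxygen with loss of dimethylamine. This is the way 3-iodochromones are made from ortho-hydroxyaryl enaminones.

## Further compounds

F0 | step 7 | none | none
F1 | step 6 | dimethyl squarate (3,4-dimethoxycyclobut-3-ene-1,2-dione) | COC1=C(OC)C(=O)C1=O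
F2 | step 6 | sodium 2-methoxy-3,4-dioxocyclobut-1-en-1-olate | COC1=C([O-])C(=O)C1=O.[Na+]
F3 | step 6 | silver 2-methoxy-3,4-dioxocyclobut-1-en-1-olate | COC1=C([O-])C(=O)C1=O.[Ag+]
F4 | step 6 | tert-butyl methyl squarate (3-tert-butoxy-4-methoxycyclobut-3-ene-1,2-dione) | COC1=C(OC(C)(C)C)C(=O)C1=O
F5 | step 6 | 2-tert-butoxy-4-hydroxy-3-methoxy-4-[5-methoxy-6-(4-methoxyphenyl)-4-oxo-4H-pyran-3-yl]cyclobut-2-en-1-one (racemic) | O=C1C(OC(C)(C)C)=C(OC)C1(O)c1coc(-c2ccc(OC)cc2)c(OC)c1=O
F6 | step 6 | 3-tert-butoxy-4-hydroxy-2-methoxy-4-[5-methoxy-6-(4-methoxyphenyl)-4-oxo-4H-pyran-3-yl]cyclobut-2-en-1-one (racemic) | O=C1C(OC)=C(OC(C)(C)C)C1(O)c1coc(-c2ccc(OC)cc2)c(OC)c1=O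
F7 | step 4 | [5-methoxy-6-(4-methoxyphenyl)-4-oxo-4H-pyran-3-yl]zinc iodide | COc1ccc(-c2occ([Zn]I)c(=O)c2OC)cc1
F0 | step 3 | none | none
A1 | alternative 1 | 2-methoxy-3-(4-methoxyphenyl)-1-[2,3,5-trimethoxy-4,6-bis(methoxymethoxy)phenyl]propane-1,3-dione | COCOc1c(C(=O)C(OC)C(=O)c2ccc(OC)cc2)c(OC)c(OC)c(OCOC)c1OC
A2 | alternative 1 | 1-iodo-2,3,5-trimethoxy-4,6-bis(methoxymethoxy)benzene | COCOc1c(I)c(OC)c(OC)c(OCOC)c1OC
A3 | alternative 1 | carbon monoxide | [C-]#[O+]
A4 | alternative 2 | 7-(benzyloxy)-5,6-dimethoxy-2-(4-methoxyphenyl)-4H-chromen-4-one | COc1ccc(-c2cc(=O)c3c(OC)c(OC)c(OCc4ccccc4)cc3o2)cc1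
A5 | alternative 2 | 5-(benzyloxy)-3,4-dimethoxy-2-(trimethylsilyl)phenyl trifluoromethanesulfonate | COc1c(OC)c(OCc2ccccc2)cc(OS(=O)(=O)C(F)(F)F)c1[Si](C)(C)C
A6 | alternative 2 | 3-(4-methoxyphenyl)prop-2-ynoic acid | COc1ccc(cc1)C#CC(=O)O
A7 | alternative 2 | 1-[4-(benzyloxy)-6-hydroxy-2,3-dimethoxyphenyl]-3-(4-methoxyphenyl)prop-2-yn-1-one | COc1ccc(cc1)C#CC(=O)c1c(O)cc(OCc2ccccc2)c(OC)c1OC
A8 | alternative 3 | 7-(benzyloxy)-3,5,6,8-tetramethoxy-2-(4-methoxyphenyl)-4H-chromen-4-one | COc1ccc(-c2oc3c(OC)c(OCc4ccccc4)c(OC)c(OC)c3c(=O)c2OC)cc1
A9 | alternative 3 | 4-(benzyloxy)-2-bromo-3,5,6-trimethoxybenzoyl chloride | COc1c(Br)c(C(Cl)=O)c(OC)c(OC)c1OCc1ccccc1
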